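## Retrosynthetic overview

- The route rests on ring A (C4a–C5–C6–C7–C8–C8a): a mirror-symmetric 6,7-dimethoxybenzene whose adjacent carbons C8a and C4a carry C1 and C4. The chain C1–C2(CH3)–C3(CH3)–C4 of ring B is the six-carbon skeleton of 2,3-dimethylbutadiene.
- The C1–aryl bond (ring C) is cut last: Friedel–Crafts attack of veratrole on the C1 benzylic cation, anti to the C2 methyl, starting from alcohol 6.
- The C1–OH comes from oxidising one of the two enantiotopic benzylic CH2 groups of the meso cis-2,3-dimethyltetralin 5; this step sets the absolute configuration. Compound 5 comes from syn hydrogenation of the C2=C3 alkene of 4.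
- Ring B of 4 is cut at C1–C8a and C4–C4a: [4+2] cycloaddition of 4,5-dimethoxybenzyne with 2,3-dimethylbutadiene.
- Ring order: ring A is bought intact in the aryne precursor, ring B is closed in step 1, ring C is attached in step 4.

Key step: step 1

Remarks on the chemistry:
- Tetralin numbering is used throughout: C1 carries the aryl group, C2 and C3 the methyls, C4 is the CH2.
- Silyl triflate 1 is taken to be a catalogue aryne precursor.
- Which antipode of the manganese catalyst in step 3 selects the required CH2 cannot be derived in advance; (R,R) is written, and the (S,S) complex is used instead if a first run shows the opposite sense.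

## Route

Step 1
Reactants: 1 4,5-dimethoxy-2-(trimethylsilyl)phenyl triflate; 2 2,3-dimethylbuta-1,3-diene
Product: 4 6,7-dimethoxy-2,3-dimethyl-1,4-dihydronaphthalene, via 4,5-dimethoxybenzyne 3 (not isolated)
Conditions: CsF (3 equiv), 2 (5 equiv), MeCN, 25 °C
Reagents that add atoms: none
Why: Fluoride attacks silicon in 1 and the ortho triflate departs, so aryne 3 is released slowly and its strained triple bond adds the s-cis conformer of 2 in a concerted suprafacial [4+2] cycloaddition; the closest known reaction type is the Diels–Alder trapping of fluoride-generated benzynes by acyclic 2,3-disubstituted butadienes to give 1,4-dihydronaphthalenes. Ring B is closed by this intermolecular [4+2] annulation, which forms C1–C8a and C4–C4a together and leaves the C2=C3 alkene carrying both methyl groups. No stereocentre is created, so only constitution has to be controlled. The selectivity required is periselectivity, cycloaddition ahead of the ene reaction with the allylic methyl hydrogens and ahead of [2+2] addition; it should be secured by the 2,3-dimethyl substitution that populates the s-cis diene, by the excess of 2, and by the low stationary aryne concentration given by sparingly soluble CsF. Regiochemistry cannot go wrong because 3 and 2 each have a twofold axis bisecting the reacting π system, which places the methoxy groups at C6 and C7.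

Step 2
Reactants: 4 6,7-dimethoxy-2,3-dimethyl-1,4-dihydronaphthalene
Product: 5 meso-(2R,3S)-6,7-dimethoxy-2,3-dimethyl-1,2,3,4-tetrahydronaphthalene (cis-dimethyl)
Conditions: H2 (5 bar), [Ir(cod)(PCy3)(py)]PF6 (5 mol %), CH2Cl2, 25 °C
Reagents that add atoms: none
Why: Homogeneous iridium-catalysed hydrogenation of a tetrasubstituted alkene should deliver both hydrogens to one face of C2=C3 faster than the double bond can migrate, so C2 and C3 are set together as the cis (meso) pair; 4 is achiral, so the face that reacts is immaterial.

Step 3
Reactants: 5 meso-(2R,3S)-6,7-dimethoxy-2,3-dimethyl-1,2,3,4-tetrahydronaphthalene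
Product: 6 (1S,2R,3R)-6,7-dimethoxy-2,3-dimethyl-1,2,3,4-tetrahydronaphthalen-1-ol
Conditions: (R,R)-(salen)MnCl (5 mol %; salen = N,N'-bis(3,5-di-tert-butylsalicylidene)cyclohexane-1,2-diamine dianion), PhIO (1 equiv), 4-phenylpyridine N-oxide (25 mol %), PhCl, −20 °C, run to partial conversion, 5 recovered
Reagents that add atoms: iodosylbenzene, O=Ic1ccccc1
Why: Proposed new method: the pentavalent oxomanganese salen species formed from PhIO should abstract a pseudo-axial benzylic hydrogen para to a ring A methoxy group and return hydroxyl to the same face (hydrogen abstraction/oxygen rebound), and because the two benzylic CH2 groups of meso 5 are enantiotopic the chiral salen pocket should favour the one bonded to the (S)-configured methine, which fixes C2 and C3 of 6 as R,R, while the C1 configuration (drawn 1S, hydroxyl anti to the methyls) is of no consequence because step 4 planarises that carbon; the closest known reaction type is chiral (salen)MnCl benzylic C–H hydroxylation of indane and tetralin derivatives (enantioselective hydroxylation, kinetic resolution, enantiotopic oxidation of 2-substituted indanes), not yet shown on a meso 2,3-dialkyltetralin carrying a dimethoxyarene.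

Step 4
Reactants: 6 (1S,2R,3R)-6,7-dimethoxy-2,3-dimethyl-1,2,3,4-tetrahydronaphthalen-1-ol; 7 veratrole
Product: 9 (1R,2R,3R)-1-(3,4-dimethoxyphenyl)-6,7-dimethoxy-2,3-dimethyl-1,2,3,4-tetrahydronaphthalene, via benzylic cation 8 (not isolated)
Conditions: Bi(OTf)3 (5 mol %), 7 (5 equiv), MeNO2, 0 to 25 °C
Reagents that add atoms: none
Why: Friedel–Crafts alkylation: the Lewis acid ionises the para-methoxy-activated benzylic alcohol to planar cation 8, which veratrole should attack through its C4 on the face opposite the adjacent C2 methyl (and the cis C3 methyl), setting C1 as R (1,2-trans) without touching C2 or C3.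

## Compound list

1 | 4,5-dimethoxy-2-(trimethylsilyl)phenyl trifluoromethanesulfonate | COc1cc(OS(=O)(=O)C(F)(F)F)c([Si](C)(C)C)cc1OC | starting material
2 | 2,3-dimethylbuta-1,3-diene | CC(=C)C(C)=C | starting material
3 | 4,5-dimethoxybenzyne (1,2-didehydro-4,5-dimethoxybenzene) | COC1=CC#CC=C1OC | intermediate
4 | 6,7-dimethoxy-2,3-dimethyl-1,4-dihydronaphthalene | COc1cc2CC(C)=C(C)Cc2cc1OC | intermediate
5 | meso-(2R,3S)-6,7-dimethoxy-2,3-dimethyl-1,2,3,4-tetrahydronaphthalene (cis-dimethyl) | COc1cc2c(cc1OC)C[C@@H](C)[C@@H](C)C2 | intermediate
6 | (1S,2R,3R)-6,7-dimethoxy-2,3-dimethyl-1,2,3,4-tetrahydronaphthalen-1-ol | O[C@@H]1c2cc(OC)c(OC)cc2C[C@@H](C)[C@H]1C | intermediate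
7 | veratrole (1,2-dimethoxybenzene) | COc1ccccc1OC | starting material
8 | C1 benzylic cation of the cis-2,3-dimethyltetralin, C2 and C3 configured as in 6 | [CH+]1c2cc(OC)c(OC)cc2C[C@@H](C)[C@H]1C | intermediate
9 | (1R,2R,3R)-1-(3,4-dimethoxyphenyl)-6,7-dimethoxy-2,3-dimethyl-1,2,3,4-tetrahydronaphthalene | COc1ccc([C@@H]2c3cc(OC)c(OC)cc3C[C@@H](C)[C@H]2C)cc1OC | target

## Summary and risks

Total step count: 4. Longest linear sequence: 4 steps (from 1).

Steps most likely to fail:

**Step 3 (proposed new method).** Three processes threaten it: weak or reversed discrimination between the two enantiotopic CH2 groups; outer-sphere electron transfer from the electron-rich ring, which would oxidise the benzylic position outside the chiral pocket; and over-oxidation of the alcohol to the ketone. The fallback sets out from 5 and uses known chemistry only: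
- DDQ in aqueous acetic acid at 25 °C oxidises one CH2 para to a methoxy group to racemic cis-6,7-dimethoxy-2,3-dimethyl-3,4-dihydronaphthalen-1(2H)-one F1; the new carbonyl deactivates the ring against a second oxidation.
- LiBH(s-Bu)3 in THF at −78 °C delivers hydride anti to the methyls and should give the racemic all-cis alcohol F2.
- Lipase-catalysed acylation (immobilised Candida antarctica lipase B, vinyl acetate, MTBE, 30 °C) is a kinetic resolution. By the usual empirical rule for secondary benzylic alcohols it should acetylate the 1R antipode, giving (1R,2R,3R)-acetate F3 and leaving the (1S,2S,3S)-alcohol F4, which is separated and discarded.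
- Acetate F3 is ionised under the conditions of step 4 (Bi(OTf)3, veratrole) to the same cation 8, and the fallback comes back to the route at 9.

**Step 2.** The double bond may migrate into conjugation with ring A before hydrogen is delivered, which would erode the cis-dimethyl relationship; dehydrogenation to the naphthalene is a second risk. The fallback sets out from 1:
- Aryne 3 (CsF, MeCN) is trapped by purchased 3,4-dimethylfuran (Cc1cocc1C) to give the oxygen-bridged cycloadduct 6,7-dimethoxy-2,3-dimethyl-1,4-dihydro-1,4-epoxynaphthalene F5.
- H2 over Pd/C in EtOAc adds to the exo face of the strained bridged alkene, which cannot migrate, and should give the meso endo,endo-dimethyl compound F6 with the methyls cis.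
- Hydrogenolysis of the two benzylic C–O bonds (H2 at 4 bar, Pd/C, AcOH, catalytic HClO4) leaves the methyl-bearing carbons untouched and comes back to the route at 5.

**Step 4.** Cation 8 may lose a proton toward the 1,2-dihydronaphthalene and be re-protonated, scrambling C2. The facial bias may be insufficient, and ring A of a second molecule may compete with veratrole. The fallback sets out from 6 and replaces the cation by a radical/organonickel pathway:
- SOCl2 in CH2Cl2 at −20 °C gives the benzylic chloride F7 (C1 epimers, used crude).
- Nickel-catalysed reductive cross-electrophile coupling with purchased 4-iodo-1,2-dimethoxybenzene (COc1ccc(I)cc1OC) follows: NiBr2·glyme, 4,4'-di-tert-butyl-2,2'-bipyridine, Zn, DMA, 25 °C. The C1 benzylic radical should be captured by the aryl–nickel species on the face anti to the C2 methyl, and the fallback comes back to the route at 9.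

Further compounds
F1 | step 3 | racemic cis-6,7-dimethoxy-2,3-dimethyl-3,4-dihydronaphthalen-1(2H)-one ((2R,3R) antipode drawn) | O=C1c2cc(OC)c(OC)cc2C[C@@H](C)[C@H]1C
F2 | step 3 | racemic all-cis-6,7-dimethoxy-2,3-dimethyl-1,2,3,4-tetrahydronaphthalen-1-ol ((1R,2R,3R) antipode drawn) | O[C@H]1c2cc(OC)c(OC)cc2C[C@@H](C)[C@H]1C
F3 | step 3 | (1R,2R,3R)-6,7-dimethoxy-2,3-dimethyl-1,2,3,4-tetrahydronaphthalen-1-yl acetate | CC(=O)O[C@H]1c2cc(OC)c(OC)cc2C[C@@H](C)[C@H]1C
F4 | step 3 | (1S,2S,3S)-6,7-dimethoxy-2,3-dimethyl-1,2,3,4-tetrahydronaphthalen-1-ol (unreacted antipode) | O[C@@H]1c2cc(OC)c(OC)cc2C[C@H](C)[C@@H]1C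
F5 | step 2 | 6,7-dimethoxy-2,3-dimethyl-1,4-dihydro-1,4-epoxynaphthalene (meso) | COc1cc2c(cc1OC)[C@H]1O[C@@H]2C(C)=C1C
F6 | step 2 | meso-2-endo,3-endo-6,7-dimethoxy-2,3-dimethyl-1,2,3,4-tetrahydro-1,4-epoxynaphthalene | COc1cc2c(cc1OC)[C@H]1O[C@@H]2[C@@H](C)[C@H]1C
F7 | step 4 | (2R,3R)-1-chloro-6,7-dimethoxy-2,3-dimethyl-1,2,3,4-tetrahydronaphthalene (C1 epimers) | ClC1c2cc(OC)c(OC)cc2C[C@@H](C)[C@H]1C
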